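The route rests on cutting both bonds at the ketone carbon C16: C15–C16 to the unbranched fifteen-carbon tether and C16–C17 to the methyl group. Because C16 carries nothing else, it is introduced as the doubly nucleophilic CH2 of tosylmethyl isocyanide, which is alkylated first by the long primary bromide and then by iodomethane without isolating the intermediate; later hydrolysis turns that carbon into the carbonyl. The precursor is 1-(15-bromopentadecyl)-3,5-dimethoxybenzene: the only ring, the resorcinol benzene ring, is masked as its base-stable dimethyl ether, and the chain C1–C15 ends in the bromide. It is built from pentadecan-15-olide and 1-bromo-3,5-dimethoxybenzene.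

Key step: step 5

Remark on the chemistry: chain atoms are numbered from the benzylic carbon (C1) to the methyl group (C17). The target has no stereocentre; the stereogenic carbon C16 present in 11, 12 and 13 is formed racemic and disappears when it becomes the carbonyl carbon. Hydrazone 6 is an E/Z mixture.

Step 1
Reactants: 1 pentadecan-15-olide
Product: 2 15-hydroxy-N-methoxy-N-methylpentadecanamide
Conditions: MeNH(OMe)·HCl (1.5 equiv), i-PrMgCl (3.0 equiv), THF, −20 → 0 °C; aq NH4Cl
Reagents that add atoms: N,O-dimethylhydroxylamine hydrochloride, CNOC.Cl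
Why: Weinreb amide formation by aminolysis of the lactone with the chloromagnesium amide of N,O-dimethylhydroxylamine should be irreversible here, because the liberated alkoxide cannot re-close a 16-membered ring.

Step 2
Reactants: 2 15-hydroxy-N-methoxy-N-methylpentadecanamide; 3 1-bromo-3,5-dimethoxybenzene
Product: 5 1-(3,5-dimethoxyphenyl)-15-hydroxypentadecan-1-one, via 3,5-dimethoxyphenylmagnesium bromide 4 (not isolated)
Conditions: 3 (2.5 equiv), Mg, I2 (cat.), THF, reflux; then 2, THF, 0 °C → rt; aq NH4Cl
Reagents that add atoms: none
Why: In this Weinreb ketone synthesis one equivalent of Grignard reagent 4 only deprotonates the hydroxyl group, and the next adds to the amide to give a magnesium-chelated tetrahedral intermediate that resists over-addition and releases the aryl ketone on aqueous quench.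

Step 3
Reactants: 5 1-(3,5-dimethoxyphenyl)-15-hydroxypentadecan-1-one
Product: 7 15-(3,5-dimethoxyphenyl)pentadecan-1-ol, via hydrazone 6 (not isolated)
Conditions: N2H4·H2O (6 equiv), KOH (5 equiv), diethylene glycol, 130 °C, then distil off water and heat at 195–200 °C
Reagents that add atoms: none
Why: In this Wolff–Kishner reduction (Huang-Minlon procedure) hydrazone 6 is deprotonated by hot KOH and loses N2 to leave the benzylic CH2, a standard deoxygenation for 3,5-dimethoxyphenyl alkyl ketones that the primary alcohol and the aryl methyl ethers should survive.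

Step 4
Reactants: 7 15-(3,5-dimethoxyphenyl)pentadecan-1-ol
Product: 8 1-(15-bromopentadecyl)-3,5-dimethoxybenzene
Conditions: CBr4 (1.3 equiv), PPh3 (1.35 equiv), CH2Cl2, 0 °C → rt
Reagents that add atoms: carbon tetrabromide, BrC(Br)(Br)Br
Why: In the Appel reaction the alkoxyphosphonium ion of the primary alcohol is displaced by bromide in an SN2 step under neutral conditions that leave the dimethoxyarene untouched.

Step 5
Reactants: 8 1-(15-bromopentadecyl)-3,5-dimethoxybenzene; 9 tosylmethyl isocyanide; 10 iodomethane
Product: 12 1-[16-isocyano-16-(4-methylphenyl)sulfonylheptadecyl]-3,5-dimethoxybenzene (racemic), via monoalkylated isocyanide 11 (not isolated)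
Conditions: 9 (1.5 equiv), n-Bu4NI (0.2 equiv), 40% aq NaOH, CH2Cl2, 0 °C → rt; organic phase separated, dried and concentrated; then NaH (2 equiv), 10 (4 equiv), DMSO/Et2O, 0 °C → rt
Reagents that add atoms: none
Why: The CH2 of 9, acidified by both the sulfonyl and the isocyano group, is deprotonated at the liquid–liquid interface, carried into CH2Cl2 as its tetrabutylammonium ion pair and alkylated by 8 in an SN2 displacement that iodide accelerates by Finkelstein exchange, forming C15–C16; the remaining, less acidic and more hindered C–H of 11 is then removed irreversibly by NaH and the tertiary carbanion is captured by the small electrophile 10, forming C16–C17. The closest known reaction type is the sequential dialkylation of tosylmethyl isocyanide used as a carbonyl dianion equivalent for unsymmetrical ketones. No ring is closed. The new quaternary carbon C16 is stereogenic but needs no control, since it is formed racemic and becomes the planar carbonyl carbon in step 6. The step needs mono- rather than bis-alkylation by the long chain, and C-alkylation without loss of the isocyanide: the order of addition (phase-transfer conditions and an excess of 9 for the slow primary bromide, strong base only for the methylation) secures the first, and the substrate secures the second because 8 has one unhindered primary C–Br bond, no acidic C–H and only base-inert aryl methyl ethers.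

Step 6
Reactants: 12 1-[16-isocyano-16-(4-methylphenyl)sulfonylheptadecyl]-3,5-dimethoxybenzene
Product: 14 17-(3,5-dimethoxyphenyl)heptadecan-2-one, via N-formyl sulfone 13 (not isolated)
Conditions: 37% aq HCl, THF/Et2O, 0 °C → rt
Reagents that add atoms: water, O
Why: In this acid hydrolysis of an α-sulfonyl isocyanide, hydration gives N-formyl sulfone 13, which expels sulfinate to an N-acyliminium ion that water converts into the ketone, while the aryl methyl ethers are stable to cold aqueous HCl.

Step 7
Reactants: 14 17-(3,5-dimethoxyphenyl)heptadecan-2-one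
Product: 15 Hansfordiol B [17-(3,5-dihydroxyphenyl)heptadecan-2-one]
Conditions: BBr3 (4 equiv), CH2Cl2, −78 °C → rt; MeOH then H2O, 0 °C
Reagents that add atoms: none
Why: In this Lewis-acid ether cleavage BBr3 coordinates each methoxy oxygen and bromide removes the methyl group by SN2, the excess reagent compensating for reversible complexation at the ketone, and hydrolysis of the aryl borates on quench should release the resorcinol.

Compound list
1 | pentadecan-15-olide (oxacyclohexadecan-2-one) | O=C1CCCCCCCCCCCCCCO1 | starting material
2 | 15-hydroxy-N-methoxy-N-methylpentadecanamide | CON(C)C(=O)CCCCCCCCCCCCCCO | intermediate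
3 | 1-bromo-3,5-dimethoxybenzene | COc1cc(Br)cc(OC)c1 | starting material
4 | 3,5-dimethoxyphenylmagnesium bromide (not isolated) | COc1cc([Mg]Br)cc(OC)c1 | intermediate
5 | 1-(3,5-dimethoxyphenyl)-15-hydroxypentadecan-1-one | COc1cc(cc(OC)c1)C(=O)CCCCCCCCCCCCCCO | intermediate
6 | 15-(3,5-dimethoxyphenyl)-15-hydrazinylidenepentadecan-1-ol (E/Z mixture, not isolated) | COc1cc(cc(OC)c1)C(=NN)CCCCCCCCCCCCCCO | intermediate
7 | 15-(3,5-dimethoxyphenyl)pentadecan-1-ol | COc1cc(CCCCCCCCCCCCCCCO)cc(OC)c1 | intermediate
8 | 1-(15-bromopentadecyl)-3,5-dimethoxybenzene (key-step precursor) | COc1cc(CCCCCCCCCCCCCCCBr)cc(OC)c1 | intermediate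
9 | tosylmethyl isocyanide [1-(isocyanomethylsulfonyl)-4-methylbenzene] | [C-]#[N+]CS(=O)(=O)c1ccc(C)cc1 | starting material
10 | iodomethane | CI | starting material
11 | 1-[16-isocyano-16-(4-methylphenyl)sulfonylhexadecyl]-3,5-dimethoxybenzene (racemic, not isolated) | [C-]#[N+]C(CCCCCCCCCCCCCCCc1cc(OC)cc(OC)c1)S(=O)(=O)c1ccc(C)cc1 | intermediate
12 | 1-[16-isocyano-16-(4-methylphenyl)sulfonylheptadecyl]-3,5-dimethoxybenzene (racemic, key-step product) | [C-]#[N+]C(C)(CCCCCCCCCCCCCCCc1cc(OC)cc(OC)c1)S(=O)(=O)c1ccc(C)cc1 | intermediate
13 | N-[17-(3,5-dimethoxyphenyl)-2-(4-methylphenyl)sulfonylheptadecan-2-yl]formamide (racemic, not isolated) | O=CNC(C)(CCCCCCCCCCCCCCCc1cc(OC)cc(OC)c1)S(=O)(=O)c1ccc(C)cc1 | intermediate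
14 | 17-(3,5-dimethoxyphenyl)heptadecan-2-one | CC(=O)CCCCCCCCCCCCCCCc1cc(OC)cc(OC)c1 | intermediate
15 | Hansfordiol B, 17-(3,5-dihydroxyphenyl)heptadecan-2-one | CC(=O)CCCCCCCCCCCCCCCc1cc(O)cc(O)c1 | target

Total step count: 7. Longest linear sequence: 7 steps (1 → 2 → 5 → 7 → 8 → 12 → 14 → 15).

Steps most likely to fail

Step 5. The long-chain bromide may react slowly at the interface, so that 9 self-condenses under base before it is alkylated. A second molecule of 8 may alkylate 11, and methylation of the hindered second anion may stall. The fallback replaces the carbonyl dianion equivalent by an acyl anion equivalent that already carries C17 (Corey–Seebach alkylation). It sets out from 8: 2-methyl-1,3-dithiane is lithiated with n-BuLi in THF at −30 °C and alkylated with 8 to give 2-[15-(3,5-dimethoxyphenyl)pentadecyl]-2-methyl-1,3-dithiane F1. The thioacetal is then removed with MeI and CaCO3 in aqueous MeCN at 50 °C, conditions chosen to avoid oxidants that could attack the electron-rich arene. The fallback comes back to the route at ketone 14.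

Step 3. Hot hydroxide in glycol may demethylate an aryl ether, the hydrazone may dimerise to the azine, and water removal may be incomplete with the waxy substrate. The fallback reorders the sequence and deoxygenates on the acid side. It sets out from 5: Appel bromination (CBr4, PPh3, CH2Cl2) should give 15-bromo-1-(3,5-dimethoxyphenyl)pentadecan-1-one F2. Ionic hydrogenation of the aryl ketone with Et3SiH in CF3CO2H (rt to 50 °C, dilute) should then reduce the carbonyl to CH2 without touching the primary bromide. The fallback comes back at bromide 8 and bypasses 7.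

Step 7. BBr3 bound at the ketone may cause enolisation and aldol-type self-condensation, or cleavage may stall at the monomethyl ether. The fallback changes the phenol protection so that no ketone ever meets BBr3. It sets out from 8: BBr3 in CH2Cl2 (−78 °C → rt) on this ketone-free bromide should give 5-(15-bromopentadecyl)benzene-1,3-diol F3, and MOMCl with i-Pr2NEt in CH2Cl2 should give 1-(15-bromopentadecyl)-3,5-bis(methoxymethoxy)benzene F4. The two-stage alkylation of step 5 with 9 and then 10 should pass through 1-[16-isocyano-16-(4-methylphenyl)sulfonylhexadecyl]-3,5-bis(methoxymethoxy)benzene F5 (not isolated) to 1-[16-isocyano-16-(4-methylphenyl)sulfonylheptadecyl]-3,5-bis(methoxymethoxy)benzene F6. HCl in MeOH/THF at 40 °C should then hydrolyse the isocyanide sulfone and both acetals in one operation. The fallback comes back at target 15.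

Further compounds
F1 | step 5 | 2-[15-(3,5-dimethoxyphenyl)pentadecyl]-2-methyl-1,3-dithiane | CC1(CCCCCCCCCCCCCCCc2cc(OC)cc(OC)c2)SCCCS1
F2 | step 3 | 15-bromo-1-(3,5-dimethoxyphenyl)pentadecan-1-one | COc1cc(cc(OC)c1)C(=O)CCCCCCCCCCCCCCBr
F3 | step 7 | 5-(15-bromopentadecyl)benzene-1,3-diol | Oc1cc(O)cc(CCCCCCCCCCCCCCCBr)c1
F4 | step 7 | 1-(15-bromopentadecyl)-3,5-bis(methoxymethoxy)benzene | COCOc1cc(CCCCCCCCCCCCCCCBr)cc(OCOC)c1
F5 | step 7 | 1-[16-isocyano-16-(4-methylphenyl)sulfonylhexadecyl]-3,5-bis(methoxymethoxy)benzene (racemic, not isolated) | [C-]#[N+]C(CCCCCCCCCCCCCCCc1cc(OCOC)cc(OCOC)c1)S(=O)(=O)c1ccc(C)cc1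
F6 | step 7 | 1-[16-isocyano-16-(4-methylphenyl)sulfonylheptadecyl]-3,5-bis(methoxymethoxy)benzene (racemic) | [C-]#[N+]C(C)(CCCCCCCCCCCCCCCc1cc(OCOC)cc(OCOC)c1)S(=O)(=O)c1ccc(C)cc1
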